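**Plan**
Germacrane numbers are used (carbocycle C1–C10, lactone carbons C11–C13, C14 on C10, C15 on C4); TBS = tert-butyldimethylsilyl, TBDPS = tert-butyldiphenylsilyl, PMB = 4-methoxybenzyl.
Retrosynthesis: the O8–acyl bond is cut first, then ring bond C7–C8, which opens the ten-membered carbocycle to a butenolide aldehyde; then the butenolide bonds C7=C11 and O6–C12, C6–C7, the alkenes C1=C10 and C4=C5, and C9–C10 and C3–C4.
Enabling feature: the α-methylene-γ-butyrolactone ring (O–C6–C7–C11–C12) carries the C8 carbinol on its β-carbon C7 and the exo-methylene C13 on C11, the pattern left when a butenolide metallated at C13 adds through C7 to a C8 aldehyde.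
Forward: the chain is joined at C4=C5, then at C1=C10, then C6–C7; the five-membered butenolide closes by metathesis, the ten-membered ring closes at C7–C8, and the ester and the C14/C15 oxidation states follow.
Stereochemistry: both ring-cis alkenes from E-selective Horner–Wadsworth–Emmons reactions; C6 from a ligand-controlled vinylzinc addition; C7 from C6 (trans fusion); C8 from the chair transition state followed by Mitsunobu inversion; the side-chain centre from (S)-2-methylbutanoic acid.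
Key step: step 19

Assumption: the CrCl2 ring closure is taken to follow the chair transition state of intermolecular allylchromium additions, so the 7,8-anti (8α) alcohol is expected and the ester is attached with inversion.

**Route**

Step 1
Reactants: 1 triethyl phosphonoacetate; 2 (3-bromopropoxy)(tert-butyl)dimethylsilane
Product: 3 ethyl 5-(tert-butyldimethylsilyloxy)-2-(diethoxyphosphoryl)pentanoate (racemic)
Conditions: NaH, NaI (cat.), DMF, 0 to 60 °C
Reagents that add atoms: none
Why: C-alkylation of the sodium enolate of a stabilised phosphonate with a primary bromide (SN2) is routine and attaches C3–C1 to the future C4; the new centre disappears in step 2, so it needs no control.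

Step 2
Reactants: 3 ethyl 5-(tert-butyldimethylsilyloxy)-2-(diethoxyphosphoryl)pentanoate; 4 2,2-dimethoxyacetaldehyde
Product: 5 ethyl (E)-2-[3-(TBSO)propyl]-4,4-dimethoxybut-2-enoate
Conditions: K2CO3, THF/H2O (4 as its commercial 60% aqueous solution), 0 °C to rt
Reagents that add atoms: none
Why: Horner–Wadsworth–Emmons olefination of the reactive glyoxal monoacetal under mild aqueous carbonate is E-selective for α-alkyl phosphonoacetates, which puts the ester carbon C15 trans to C6 and hence C3 cis to C6, as the ring-cis C4=C5 alkene requires.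

Step 3
Reactants: 5 ethyl (E)-2-[3-(TBSO)propyl]-4,4-dimethoxybut-2-enoate
Product: 6 (E)-2-[3-(TBSO)propyl]-4,4-dimethoxybut-2-en-1-ol
Conditions: i-Bu2AlH (2.5 equiv), CH2Cl2, −78 °C; aq. potassium sodium tartrate
Reagents that add atoms: none
Why: 1,2-reduction of an enoate to the allylic alcohol with i-Bu2AlH at low temperature is standard and leaves the acetal, the silyl ether and the alkene geometry untouched.

Step 4
Reactants: 6 (E)-2-[3-(TBSO)propyl]-4,4-dimethoxybut-2-en-1-ol
Product: 7 (E)-1-(TBDPSO)-2-[3-(TBSO)propyl]-4,4-dimethoxybut-2-ene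
Conditions: TBDPSCl, imidazole, DMF, 0 °C to rt
Reagents that add atoms: tert-butyl(chloro)diphenylsilane, CC(C)(C)[Si](Cl)(c1ccccc1)c1ccccc1
Why: silylation of a primary allylic alcohol is routine and gives the C15 ether that has to outlast every later step.

Step 5
Reactants: 7 (E)-1-(TBDPSO)-2-[3-(TBSO)propyl]-4,4-dimethoxybut-2-ene
Product: 8 (E)-4-[(TBDPSO)methyl]-6,6-dimethoxyhex-4-en-1-ol
Conditions: camphorsulfonic acid (0.1 equiv), MeOH, 0 °C
Reagents that add atoms: none
Why: acid-catalysed methanolysis cleaves a primary TBS ether far faster than a primary TBDPS ether, and in methanol the dimethyl acetal can only exchange with itself.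

Step 6
Reactants: 8 (E)-4-[(TBDPSO)methyl]-6,6-dimethoxyhex-4-en-1-ol
Product: 9 (E)-4-[(TBDPSO)methyl]-6,6-dimethoxyhex-4-enal
Conditions: n-Pr4N[RuO4] (5 mol%), NMO, 4 Å molecular sieves, CH2Cl2, rt
Reagents that add atoms: none
Why: the Ley–Griffith oxidation is neutral and converts the primary alcohol into the C1 aldehyde without touching the acid-sensitive acetal or the silyl ether.

Step 7
Reactants: 1 triethyl phosphonoacetate; 10 (2-bromoethoxy)(tert-butyl)dimethylsilane
Product: 11 ethyl 4-(tert-butyldimethylsilyloxy)-2-(diethoxyphosphoryl)butanoate (racemic)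
Conditions: NaH, NaI (cat.), DMF, 0 to 70 °C
Reagents that add atoms: none
Why: the same enolate alkylation as in step 1, now with the two-carbon bromide, gives the phosphonate that carries C9 and the masked C8.

Step 8
Reactants: 9 (E)-4-[(TBDPSO)methyl]-6,6-dimethoxyhex-4-enal; 11 ethyl 4-(tert-butyldimethylsilyloxy)-2-(diethoxyphosphoryl)butanoate
Product: 12 ethyl (2E,6E)-2-[2-(TBSO)ethyl]-6-[(TBDPSO)methyl]-8,8-dimethoxyocta-2,6-dienoate
Conditions: NaH, THF, 0 °C to rt
Reagents that add atoms: none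
Why: Horner–Wadsworth–Emmons olefination of an unbranched aldehyde with an α-alkyl phosphonoacetate is E-selective, so the ester carbon C14 ends trans to C2 and C9 cis to C2 (the ring-cis C1=C10 alkene); any minor geometric isomer should be removable by chromatography.

Step 9
Reactants: 12 ethyl (2E,6E)-2-[2-(TBSO)ethyl]-6-[(TBDPSO)methyl]-8,8-dimethoxyocta-2,6-dienoate
Product: 13 (2E,6E)-2-[2-(TBSO)ethyl]-6-[(TBDPSO)methyl]-8,8-dimethoxyocta-2,6-dien-1-ol
Conditions: i-Bu2AlH (2.5 equiv), CH2Cl2, −78 °C; aq. potassium sodium tartrate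
Reagents that add atoms: none
Why: low-temperature i-Bu2AlH reduction of the enoate gives the C14 allylic alcohol with no effect on the acetal, the silyl ethers or either alkene.

Step 10
Reactants: 13 (2E,6E)-2-[2-(TBSO)ethyl]-6-[(TBDPSO)methyl]-8,8-dimethoxyocta-2,6-dien-1-ol
Product: 14 (2E,6E)-1-(PMBO)-2-[2-(TBSO)ethyl]-6-[(TBDPSO)methyl]-8,8-dimethoxyocta-2,6-diene
Conditions: NaH, PMBCl, n-Bu4NI (cat.), DMF, 0 °C to rt
Reagents that add atoms: 4-methoxybenzyl chloride, COc1ccc(CCl)cc1
Why: Williamson etherification of the allylic alkoxide gives the C14 PMB ether, which is orthogonal to both silyl ethers and can be removed oxidatively late in the route.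

Step 11
Reactants: 14 (2E,6E)-1-(PMBO)-2-[2-(TBSO)ethyl]-6-[(TBDPSO)methyl]-8,8-dimethoxyocta-2,6-diene
Product: 15 (2E,6E)-3-[(TBDPSO)methyl]-7-[(PMBO)methyl]-9-(TBSO)nona-2,6-dienal
Conditions: PPTS (0.2 equiv), acetone/H2O 9:1, rt
Reagents that add atoms: water, O
Why: acetals of α,β-unsaturated aldehydes hydrolyse under very mild acid because the oxocarbenium ion is allylically stabilised, and under these conditions the silyl and PMB ethers and the alkene geometry should survive.

Step 12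
Reactants: 15 (2E,6E)-3-[(TBDPSO)methyl]-7-[(PMBO)methyl]-9-(TBSO)nona-2,6-dienal
Product: 16 (3S,4E,8E)-5-[(TBDPSO)methyl]-9-[(PMBO)methyl]-11-(TBSO)undeca-1,4,8-trien-3-ol
Conditions: Zn(CH=CH2)2 (from CH2=CHMgBr and ZnCl2, magnesium salts removed with 1,4-dioxane), (−)-MIB [(2S)-3-exo-morpholinoisoborneol] (10 mol%), toluene, −20 to 0 °C; aq. NH4Cl
Reagents that add atoms: divinylzinc, C=C[Zn]C=C
Why: amino-alcohol-catalysed addition of an alkenylzinc reagent to an enal is an established catalytic asymmetric vinylation, and (−)-MIB should direct the vinyl group to the Si face of the aldehyde, setting C6 as S in 16 (the arrangement that is named 6R once the lactone is in place).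

Step 13
Reactants: 16 (3S,4E,8E)-5-[(TBDPSO)methyl]-9-[(PMBO)methyl]-11-(TBSO)undeca-1,4,8-trien-3-ol; 17 2-(diethoxyphosphoryl)acetic acid
Product: 18 (3S,4E,8E)-5-[(TBDPSO)methyl]-9-[(PMBO)methyl]-11-(TBSO)undeca-1,4,8-trien-3-yl 2-(diethoxyphosphoryl)acetate
Conditions: EDC·HCl, DMAP (0.1 equiv), CH2Cl2, 0 °C to rt
Reagents that add atoms: none
Why: Steglich esterification of a secondary alcohol under neutral carbodiimide conditions avoids ionisation of the bis-allylic carbinol and leaves C6 unchanged.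

Step 14
Reactants: 18 (3S,4E,8E)-5-[(TBDPSO)methyl]-9-[(PMBO)methyl]-11-(TBSO)undeca-1,4,8-trien-3-yl 2-(diethoxyphosphoryl)acetate
Product: 20 (3S,4E,8E)-5-[(TBDPSO)methyl]-9-[(PMBO)methyl]-11-(TBSO)undeca-1,4,8-trien-3-yl 2-(hydroxymethyl)acrylate, via hydroxymethyl phosphonoacetate 19 (not isolated)
Conditions: 37% aq. HCHO (excess), K2CO3, THF/H2O, rt
Reagents that add atoms: formaldehyde, C=O
Why: phosphonoacetates undergo aldol addition to formaldehyde followed by Horner–Wadsworth–Emmons olefination with a second formaldehyde under aqueous K2CO3, a standard entry to 2-(hydroxymethyl)acrylates that installs C11=CH2 and C13–OH here without a protecting group.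

Step 15
Reactants: 20 (3S,4E,8E)-5-[(TBDPSO)methyl]-9-[(PMBO)methyl]-11-(TBSO)undeca-1,4,8-trien-3-yl 2-(hydroxymethyl)acrylate
Product: 21 (R)-3-(hydroxymethyl)-5-[(1E,5E)-2-[(TBDPSO)methyl]-6-[(PMBO)methyl]-8-(TBSO)octa-1,5-dien-1-yl]furan-2(5H)-one
Conditions: second-generation Grubbs catalyst (5 mol%), CH2Cl2 (5 mM), 40 °C
Reagents that add atoms: none
Why: ring-closing metathesis between a terminal vinyl group and an acrylate is a standard butenolide synthesis (five-membered ring, ethene lost); the ruthenium carbene forms at the only monosubstituted alkene, the two trisubstituted alkenes are too hindered to compete, and C6 is untouched (its descriptor becomes R by priority only).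

Step 16
Reactants: 21 (R)-3-(hydroxymethyl)-5-[(1E,5E)-2-[(TBDPSO)methyl]-6-[(PMBO)methyl]-8-(TBSO)octa-1,5-dien-1-yl]furan-2(5H)-one
Product: 22 (R)-3-(bromomethyl)-5-[(1E,5E)-2-[(TBDPSO)methyl]-6-[(PMBO)methyl]-8-(TBSO)octa-1,5-dien-1-yl]furan-2(5H)-one
Conditions: CBr4, PPh3, CH2Cl2, −20 to 0 °C
Reagents that add atoms: tetrabromomethane, BrC(Br)(Br)Br
Why: the Appel reaction converts the primary allylic alcohol into the C13 bromide under neutral conditions that neither epimerise the γ-position of the butenolide nor disturb the ethers.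

Step 17
Reactants: 22 (R)-3-(bromomethyl)-5-[(1E,5E)-2-[(TBDPSO)methyl]-6-[(PMBO)methyl]-8-(TBSO)octa-1,5-dien-1-yl]furan-2(5H)-one
Product: 23 (R)-3-(bromomethyl)-5-[(1E,5E)-2-[(TBDPSO)methyl]-8-hydroxy-6-[(PMBO)methyl]octa-1,5-dien-1-yl]furan-2(5H)-one
Conditions: camphorsulfonic acid (0.2 equiv), MeOH/CH2Cl2 1:1, 0 °C, short reaction time
Reagents that add atoms: none
Why: acidic methanolysis removes the primary TBS ether selectively in the presence of the TBDPS and PMB ethers, and in the absence of base or amine the allylic bromide and the butenolide should persist.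

Step 18
Reactants: 23 (R)-3-(bromomethyl)-5-[(1E,5E)-2-[(TBDPSO)methyl]-8-hydroxy-6-[(PMBO)methyl]octa-1,5-dien-1-yl]furan-2(5H)-one
Product: 24 (3E,7E)-8-[(R)-4-(bromomethyl)-5-oxo-2,5-dihydrofuran-2-yl]-7-[(TBDPSO)methyl]-3-[(PMBO)methyl]octa-3,7-dienal
Conditions: Dess–Martin periodinane, NaHCO3 (buffer), CH2Cl2, 0 °C; crude aldehyde used at once
Reagents that add atoms: none
Why: buffered Dess–Martin oxidation gives β,γ-unsaturated aldehydes without migration of the C1=C10 double bond into conjugation, and immediate use limits any later isomerisation.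

Step 19
Reactants: 24 (3E,7E)-8-[(R)-4-(bromomethyl)-5-oxo-2,5-dihydrofuran-2-yl]-7-[(TBDPSO)methyl]-3-[(PMBO)methyl]octa-3,7-dienal
Product: 26 (3aR,4S,6E,10E,11aR)-4-hydroxy-6-[(PMBO)methyl]-10-[(TBDPSO)methyl]-3-methylene-3a,4,5,8,9,11a-hexahydrocyclodeca[b]furan-2(3H)-one (8α-alcohol; 6R 7R 8S in germacrane numbers), via allylchromium dichloride 25 (not isolated)
Conditions: CrCl2 (10 equiv), THF, rt, syringe-pump addition of 24 over 10 h to a final 2 mM; aq. NH4Cl
Reagents that add atoms: none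
Why: Proposed new method: two equivalents of CrCl2 (divalent chromium) reduce the C13–Br bond of 24 to the allylchromium dichloride 25 (trivalent chromium), whose γ-carbon C7 adds to the tethered C8 aldehyde through a six-membered chair transition state (Cr–O=C8···C7=C11–C13), so that C7–C8 forms with allylic transposition and the C11=C13 methylene conjugated to the lactone carbonyl appears in the same event. The closest known reactions are the intermolecular chromium-, zinc- or indium-mediated additions of 3-(bromomethyl)furan-2(5H)-ones to aldehydes, which give β-(hydroxyalkyl)-α-methylene-γ-butyrolactones, and Nozaki–Hiyama–Kishi macrocyclisations of simple allylic bromides; their union in one ring closure is the untested part. The ten-membered carbocycle C1–C10 closes by intramolecular carbonyl addition in which only C7 of the allyl unit becomes a ring atom, the two ring-cis trisubstituted alkenes bending the chain back towards the butenolide. C7 is set by C6: the chain leaves C6 on one face of the flat butenolide and the chromium-bearing chair can assemble without clashing with it only on the other face, which gives the trans ring fusion (7R). C8 is set by the chair: C6 is held trans to C13 by the lactone ring and is therefore equatorial like the γ-substituent of an E-crotyl reagent, C9 takes the equatorial site on the aldehyde carbon, and the 7,8-anti alcohol with the hydroxyl α (8S) should result. The step needs γ- rather than α-attack, ring closure rather than oligomerisation and an intact β,γ-unsaturated aldehyde; the first is inherent in allylchromium reagents, the second is secured by slow addition at high dilution and the third by the neutral, aprotic medium.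

Step 20
Reactants: 26 (3aR,4S,6E,10E,11aR)-4-hydroxy-6-[(PMBO)methyl]-10-[(TBDPSO)methyl]-3-methylene-3a,4,5,8,9,11a-hexahydrocyclodeca[b]furan-2(3H)-one; 27 (S)-2-methylbutanoic acid
Product: 28 (3aR,4R,6E,10E,11aR)-6-[(PMBO)methyl]-10-[(TBDPSO)methyl]-3-methylene-2-oxo-2,3,3a,4,5,8,9,11a-octahydrocyclodeca[b]furan-4-yl (S)-2-methylbutanoate
Conditions: PPh3, DIAD, toluene, 0 °C to rt
Reagents that add atoms: none
Why: the Mitsunobu reaction esterifies a secondary alcohol with SN2 inversion, turning the 8α-alcohol (8S) into the 8β-ester (8R), while the α-centre of the acid, which reacts only as a carboxylate nucleophile, is not at risk.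

Step 21
Reactants: 28 (3aR,4R,6E,10E,11aR)-6-[(PMBO)methyl]-10-[(TBDPSO)methyl]-3-methylene-2-oxo-2,3,3a,4,5,8,9,11a-octahydrocyclodeca[b]furan-4-yl (S)-2-methylbutanoate
Product: 29 (3aR,4R,6E,10E,11aR)-6-(hydroxymethyl)-10-[(TBDPSO)methyl]-3-methylene-2-oxo-2,3,3a,4,5,8,9,11a-octahydrocyclodeca[b]furan-4-yl (S)-2-methylbutanoate
Conditions: DDQ, CH2Cl2/pH 7 phosphate buffer 10:1, 0 °C
Reagents that add atoms: none
Why: oxidative cleavage of a PMB ether with DDQ in wet CH2Cl2 is selective in the presence of a silyl ether, esters and the α-methylene lactone.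

Step 22
Reactants: 29 (3aR,4R,6E,10E,11aR)-6-(hydroxymethyl)-10-[(TBDPSO)methyl]-3-methylene-2-oxo-2,3,3a,4,5,8,9,11a-octahydrocyclodeca[b]furan-4-yl (S)-2-methylbutanoate
Product: 30 (3aR,4R,6E,10E,11aR)-6-formyl-10-[(TBDPSO)methyl]-3-methylene-2-oxo-2,3,3a,4,5,8,9,11a-octahydrocyclodeca[b]furan-4-yl (S)-2-methylbutanoate
Conditions: MnO2 (activated, excess), CH2Cl2, rt
Reagents that add atoms: none
Why: MnO2 oxidises primary allylic alcohols to enals chemoselectively and without geometric isomerisation, and C14–OH is the only free hydroxyl at this stage.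

Step 23
Reactants: 30 (3aR,4R,6E,10E,11aR)-6-formyl-10-[(TBDPSO)methyl]-3-methylene-2-oxo-2,3,3a,4,5,8,9,11a-octahydrocyclodeca[b]furan-4-yl (S)-2-methylbutanoate
Product: 31 (3aR,4R,6E,10E,11aR)-6-formyl-10-(hydroxymethyl)-3-methylene-2-oxo-2,3,3a,4,5,8,9,11a-octahydrocyclodeca[b]furan-4-yl (S)-2-methylbutanoate (CNP0168859.6)
Conditions: HF·pyridine, THF, 0 °C to rt
Reagents that add atoms: none
Why: HF·pyridine cleaves the TBDPS ether under mildly acidic, non-basic conditions that spare the enal, the ester and the Michael-accepting α-methylene lactone.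

**Compound list**
1 | triethyl phosphonoacetate | CCOC(=O)CP(=O)(OCC)OCC | starting material
2 | (3-bromopropoxy)(tert-butyl)dimethylsilane | CC(C)(C)[Si](C)(C)OCCCBr | starting material
3 | ethyl 5-(tert-butyldimethylsilyloxy)-2-(diethoxyphosphoryl)pentanoate (racemic) | CCOC(=O)C(CCCO[Si](C)(C)C(C)(C)C)P(=O)(OCC)OCC | intermediate
4 | 2,2-dimethoxyacetaldehyde | COC(OC)C=O | starting material
5 | ethyl (E)-2-[3-(TBSO)propyl]-4,4-dimethoxybut-2-enoate | COC(OC)/C=C(/C(=O)OCC)CCCO[Si](C)(C)C(C)(C)C | intermediate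
6 | (E)-2-[3-(TBSO)propyl]-4,4-dimethoxybut-2-en-1-ol | COC(OC)/C=C(/CO)CCCO[Si](C)(C)C(C)(C)C | intermediate
7 | (E)-1-(TBDPSO)-2-[3-(TBSO)propyl]-4,4-dimethoxybut-2-ene | COC(OC)/C=C(/CO[Si](c1ccccc1)(c1ccccc1)C(C)(C)C)CCCO[Si](C)(C)C(C)(C)C | intermediate
8 | (E)-4-[(TBDPSO)methyl]-6,6-dimethoxyhex-4-en-1-ol | COC(OC)/C=C(/CO[Si](c1ccccc1)(c1ccccc1)C(C)(C)C)CCCO | intermediate
9 | (E)-4-[(TBDPSO)methyl]-6,6-dimethoxyhex-4-enal | COC(OC)/C=C(/CO[Si](c1ccccc1)(c1ccccc1)C(C)(C)C)CCC=O | intermediate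
10 | (2-bromoethoxy)(tert-butyl)dimethylsilane | CC(C)(C)[Si](C)(C)OCCBr | starting material
11 | ethyl 4-(tert-butyldimethylsilyloxy)-2-(diethoxyphosphoryl)butanoate (racemic) | CCOC(=O)C(CCO[Si](C)(C)C(C)(C)C)P(=O)(OCC)OCC | intermediate
12 | ethyl (2E,6E)-2-[2-(TBSO)ethyl]-6-[(TBDPSO)methyl]-8,8-dimethoxyocta-2,6-dienoate | COC(OC)/C=C(/CO[Si](c1ccccc1)(c1ccccc1)C(C)(C)C)CC/C=C(/C(=O)OCC)CCO[Si](C)(C)C(C)(C)C | intermediate
13 | (2E,6E)-2-[2-(TBSO)ethyl]-6-[(TBDPSO)methyl]-8,8-dimethoxyocta-2,6-dien-1-ol | COC(OC)/C=C(/CO[Si](c1ccccc1)(c1ccccc1)C(C)(C)C)CC/C=C(/CO)CCO[Si](C)(C)C(C)(C)C | intermediate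
14 | (2E,6E)-1-(PMBO)-2-[2-(TBSO)ethyl]-6-[(TBDPSO)methyl]-8,8-dimethoxyocta-2,6-diene | COC(OC)/C=C(/CO[Si](c1ccccc1)(c1ccccc1)C(C)(C)C)CC/C=C(/COCc1ccc(OC)cc1)CCO[Si](C)(C)C(C)(C)C | intermediate
15 | (2E,6E)-3-[(TBDPSO)methyl]-7-[(PMBO)methyl]-9-(TBSO)nona-2,6-dienal | O=C/C=C(/CO[Si](c1ccccc1)(c1ccccc1)C(C)(C)C)CC/C=C(/COCc1ccc(OC)cc1)CCO[Si](C)(C)C(C)(C)C | intermediate
16 | (3S,4E,8E)-5-[(TBDPSO)methyl]-9-[(PMBO)methyl]-11-(TBSO)undeca-1,4,8-trien-3-ol | C=C[C@H](O)/C=C(/CO[Si](c1ccccc1)(c1ccccc1)C(C)(C)C)CC/C=C(/COCc1ccc(OC)cc1)CCO[Si](C)(C)C(C)(C)C | intermediate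
17 | 2-(diethoxyphosphoryl)acetic acid | OC(=O)CP(=O)(OCC)OCC | starting material
18 | (3S,4E,8E)-5-[(TBDPSO)methyl]-9-[(PMBO)methyl]-11-(TBSO)undeca-1,4,8-trien-3-yl 2-(diethoxyphosphoryl)acetate | CCOP(=O)(OCC)CC(=O)O[C@@H](C=C)/C=C(/CO[Si](c1ccccc1)(c1ccccc1)C(C)(C)C)CC/C=C(/COCc1ccc(OC)cc1)CCO[Si](C)(C)C(C)(C)C | intermediate
19 | (3S,4E,8E)-5-[(TBDPSO)methyl]-9-[(PMBO)methyl]-11-(TBSO)undeca-1,4,8-trien-3-yl 2-(diethoxyphosphoryl)-3-hydroxypropanoate (both epimers at the phosphonate carbon; not isolated) | CCOP(=O)(OCC)C(CO)C(=O)O[C@@H](C=C)/C=C(/CO[Si](c1ccccc1)(c1ccccc1)C(C)(C)C)CC/C=C(/COCc1ccc(OC)cc1)CCO[Si](C)(C)C(C)(C)C | intermediate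
20 | (3S,4E,8E)-5-[(TBDPSO)methyl]-9-[(PMBO)methyl]-11-(TBSO)undeca-1,4,8-trien-3-yl 2-(hydroxymethyl)acrylate | C=C(CO)C(=O)O[C@@H](C=C)/C=C(/CO[Si](c1ccccc1)(c1ccccc1)C(C)(C)C)CC/C=C(/COCc1ccc(OC)cc1)CCO[Si](C)(C)C(C)(C)C | intermediate
21 | (R)-3-(hydroxymethyl)-5-[(1E,5E)-2-[(TBDPSO)methyl]-6-[(PMBO)methyl]-8-(TBSO)octa-1,5-dien-1-yl]furan-2(5H)-one | O=C1O[C@H](/C=C(/CO[Si](c2ccccc2)(c2ccccc2)C(C)(C)C)CC/C=C(/COCc2ccc(OC)cc2)CCO[Si](C)(C)C(C)(C)C)C=C1CO | intermediate
22 | (R)-3-(bromomethyl)-5-[(1E,5E)-2-[(TBDPSO)methyl]-6-[(PMBO)methyl]-8-(TBSO)octa-1,5-dien-1-yl]furan-2(5H)-one | O=C1O[C@H](/C=C(/CO[Si](c2ccccc2)(c2ccccc2)C(C)(C)C)CC/C=C(/COCc2ccc(OC)cc2)CCO[Si](C)(C)C(C)(C)C)C=C1CBr | intermediate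
23 | (R)-3-(bromomethyl)-5-[(1E,5E)-2-[(TBDPSO)methyl]-8-hydroxy-6-[(PMBO)methyl]octa-1,5-dien-1-yl]furan-2(5H)-one | O=C1O[C@H](/C=C(/CO[Si](c2ccccc2)(c2ccccc2)C(C)(C)C)CC/C=C(/COCc2ccc(OC)cc2)CCO)C=C1CBr | intermediate
24 | (3E,7E)-8-[(R)-4-(bromomethyl)-5-oxo-2,5-dihydrofuran-2-yl]-7-[(TBDPSO)methyl]-3-[(PMBO)methyl]octa-3,7-dienal | O=C1O[C@H](/C=C(/CO[Si](c2ccccc2)(c2ccccc2)C(C)(C)C)CC/C=C(/COCc2ccc(OC)cc2)CC=O)C=C1CBr | intermediate
25 | allylchromium dichloride derived from 24 (CrCl2 in place of Br on C13; trivalent chromium; not isolated) | O=C1O[C@H](/C=C(/CO[Si](c2ccccc2)(c2ccccc2)C(C)(C)C)CC/C=C(/COCc2ccc(OC)cc2)CC=O)C=C1C[Cr](Cl)Cl | intermediate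
26 | (3aR,4S,6E,10E,11aR)-4-hydroxy-6-[(PMBO)methyl]-10-[(TBDPSO)methyl]-3-methylene-3a,4,5,8,9,11a-hexahydrocyclodeca[b]furan-2(3H)-one (8α-alcohol) | C=C1C(=O)O[C@@H]2/C=C(/CO[Si](c3ccccc3)(c3ccccc3)C(C)(C)C)CC/C=C(/COCc3ccc(OC)cc3)C[C@H](O)[C@@H]12 | intermediate
27 | (S)-2-methylbutanoic acid | CC[C@H](C)C(=O)O | starting material
28 | (3aR,4R,6E,10E,11aR)-6-[(PMBO)methyl]-10-[(TBDPSO)methyl]-3-methylene-2-oxo-2,3,3a,4,5,8,9,11a-octahydrocyclodeca[b]furan-4-yl (S)-2-methylbutanoate | C=C1C(=O)O[C@@H]2/C=C(/CO[Si](c3ccccc3)(c3ccccc3)C(C)(C)C)CC/C=C(/COCc3ccc(OC)cc3)C[C@@H](OC(=O)[C@@H](C)CC)[C@@H]12 | intermediate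
29 | (3aR,4R,6E,10E,11aR)-6-(hydroxymethyl)-10-[(TBDPSO)methyl]-3-methylene-2-oxo-2,3,3a,4,5,8,9,11a-octahydrocyclodeca[b]furan-4-yl (S)-2-methylbutanoate | C=C1C(=O)O[C@@H]2/C=C(/CO[Si](c3ccccc3)(c3ccccc3)C(C)(C)C)CC/C=C(/CO)C[C@@H](OC(=O)[C@@H](C)CC)[C@@H]12 | intermediate
30 | (3aR,4R,6E,10E,11aR)-6-formyl-10-[(TBDPSO)methyl]-3-methylene-2-oxo-2,3,3a,4,5,8,9,11a-octahydrocyclodeca[b]furan-4-yl (S)-2-methylbutanoate | C=C1C(=O)O[C@@H]2/C=C(/CO[Si](c3ccccc3)(c3ccccc3)C(C)(C)C)CC/C=C(/C=O)C[C@@H](OC(=O)[C@@H](C)CC)[C@@H]12 | intermediate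
31 | (3aR,4R,6E,10E,11aR)-6-formyl-10-(hydroxymethyl)-3-methylene-2-oxo-2,3,3a,4,5,8,9,11a-octahydrocyclodeca[b]furan-4-yl (S)-2-methylbutanoate | C=C1C(=O)O[C@@H]2/C=C(/CO)CC/C=C(/C=O)C[C@@H](OC(=O)[C@@H](C)CC)[C@@H]12 | target

**Step count**
Total: 23 steps. Longest linear sequence: 22 steps (steps 1–6 and 8–23, from 1 to 31); step 7 is a one-step branch.

**Steps most likely to fail**

Step 19 (proposed new method). What may go wrong: the chair with C9 equatorial may be disfavoured by strain in the forming ten-membered ring, so that the aldehyde is attacked on its other face and the hydroxyl ends on the β-face in part or in full. Fallback: setting out from 24, material of this kind, (3aR,4R,6E,10E,11aR)-8β-alcohol F1, is not discarded. Steglich acylation of F1 with acid 27 (EDC·HCl, DMAP, CH2Cl2, 0 °C to rt) is a known esterification with retention at C8 and returns to the route at 28. Because 26 is esterified with inversion and F1 with retention, both C8 epimers converge on 28. This fallback covers the facial outcome only, not a failure of the ring to close.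

Step 20. What may go wrong: the activated C8 oxygen may be lost by elimination towards C9, or substitution at the hindered secondary centre by the weakly acidic branched acid may stall. Fallback: setting out from 26, sulfonylation (MsCl, Et3N, CH2Cl2, −20 °C) gives the 8α-methanesulfonate F2. Displacement with cesium (S)-2-methylbutanoate (from 27 and Cs2CO3) and 18-crown-6 in toluene at 60 °C is a known SN2 inversion of a secondary sulfonate by a carboxylate and returns to the route at 28.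

Step 12. What may go wrong: uncatalysed background addition of the vinylzinc reagent and weak face discrimination on the β,β-disubstituted enal, that is, low enantioselectivity at C6. Fallback: setting out from 15, zinc–ProPhenol-catalysed addition of trimethylsilylacetylene (Me2Zn, the ProPhenol antipode that delivers the alkyne to the Si face, Ph3P=O, toluene) gives the (R)-configured silylated propargylic alcohol F3. It has the same spatial arrangement as 16; the descriptor differs because alkynyl outranks the alkenyl group. K2CO3 in MeOH removes the silyl group to give the terminal alkyne F4, and semi-hydrogenation (H2, Pd/CaCO3 poisoned with Pb(OAc)2, quinoline, EtOAc) returns to the route at 16.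

**Further compounds**
F1 | step 19 | (3aR,4R,6E,10E,11aR)-4-hydroxy-6-[(PMBO)methyl]-10-[(TBDPSO)methyl]-3-methylene-3a,4,5,8,9,11a-hexahydrocyclodeca[b]furan-2(3H)-one (8β-alcohol) | C=C1C(=O)O[C@@H]2/C=C(/CO[Si](c3ccccc3)(c3ccccc3)C(C)(C)C)CC/C=C(/COCc3ccc(OC)cc3)C[C@@H](O)[C@@H]12
F2 | step 20 | (3aS,4S,6E,10E,11aR)-6-[(PMBO)methyl]-10-[(TBDPSO)methyl]-3-methylene-2-oxo-2,3,3a,4,5,8,9,11a-octahydrocyclodeca[b]furan-4-yl methanesulfonate (8α-methanesulfonate of 26; the 3a descriptor changes by priority only) | C=C1C(=O)O[C@@H]2/C=C(/CO[Si](c3ccccc3)(c3ccccc3)C(C)(C)C)CC/C=C(/COCc3ccc(OC)cc3)C[C@H](OS(C)(=O)=O)[C@@H]12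
F3 | step 12 | (3R,4E,8E)-5-[(TBDPSO)methyl]-9-[(PMBO)methyl]-11-(TBSO)-1-(trimethylsilyl)undeca-4,8-dien-1-yn-3-ol | C[Si](C)(C)C#C[C@H](O)/C=C(/CO[Si](c1ccccc1)(c1ccccc1)C(C)(C)C)CC/C=C(/COCc1ccc(OC)cc1)CCO[Si](C)(C)C(C)(C)C
F4 | step 12 | (3R,4E,8E)-5-[(TBDPSO)methyl]-9-[(PMBO)methyl]-11-(TBSO)undeca-4,8-dien-1-yn-3-ol | C#C[C@H](O)/C=C(/CO[Si](c1ccccc1)(c1ccccc1)C(C)(C)C)CC/C=C(/COCc1ccc(OC)cc1)CCO[Si](C)(C)C(C)(C)C
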